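Assumption: the target, 7-hydroxy-2-(4-hydroxyphenyl)-3,5,6,8-tetramethoxy-4H-chromen-4-one, has no stereocentre, so no enantiocontrol is needed; the only stereo-element on the way is the E-alkene of chalcone 13, which disappears on cyclisation.

**Retrosynthetic overview**
1. Target 19 ⇐ hydrogenolysis of the 7,4'-dibenzyl ether 18 ⇐ 3-O-methylation of flavonol 17 ⇐ C3-hydroxylation of flavone 15.
2. Flavone 15 (pyranone ring C, the only ring made, formed last) ⇐ oxidative cyclisation of 2'-hydroxychalcone 13 ⇐ Claisen–Schmidt aldol condensation of acetophenone 10 with 4-(benzyloxy)benzaldehyde 11 (forms the future C2–C3 bond).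
3. Acetophenone 10 ⇐ selective 4-O-benzylation of 9 ⇐ chelation-controlled ortho-demethylation of 7 ⇐ lithiation/Weinreb acetylation of the pentaoxygenated arene 4.
4. Arene 4 ⇐ double Cu-catalysed methoxylation of dibromide 3 ⇐ 4,6-dibromination of MOM-protected 2,6-dimethoxyphenol (rings A and B are bought as benzene rings).

**Route**

Step 1
Reactants: 1 2,6-dimethoxyphenol
Product: 2 1,3-dimethoxy-2-(methoxymethoxy)benzene
Conditions: MOMCl (1.3 equiv), K2CO3 (2 equiv), DMF, 0 °C → rt
Reagents that add atoms: chloromethyl methyl ether COCCl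
Why: Williamson-type O-alkylation of the phenoxide (MOM protection) gives an acetal that is stable to the base, Cu/alkoxide and organolithium conditions that follow.

Step 2
Reactants: 2 1,3-dimethoxy-2-(methoxymethoxy)benzene
Product: 3 1,5-dibromo-2,4-dimethoxy-3-(methoxymethoxy)benzene
Conditions: NBS (2.1 equiv), MeCN, 0 °C → rt, dark
Reagents that add atoms: N-bromosuccinimide O=C1CCC(=O)N1Br
Why: Electrophilic aromatic bromination goes to the two positions that are para to one OMe and ortho to the other, because the central, twisted OMOM group activates its own para position only weakly (same pattern as pyrogallol trimethyl ether).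

Step 3
Reactants: 3 1,5-dibromo-2,4-dimethoxy-3-(methoxymethoxy)benzene
Product: 4 1,2,4,5-tetramethoxy-3-(methoxymethoxy)benzene
Conditions: NaOMe (6 equiv), CuI (20 mol %), MeOH/DMF, 110 °C
Reagents that add atoms: sodium methoxide [Na+].[O-]C
Why: Ullmann-type copper-catalysed methoxylation replaces both aryl bromides, and the MOM acetal is inert to alkoxide.

Step 4
Reactants: 4 1,2,4,5-tetramethoxy-3-(methoxymethoxy)benzene
Product: 7 1-[2,3,5,6-tetramethoxy-4-(methoxymethoxy)phenyl]ethan-1-one, via aryllithium 5 (not isolated), via lithium hemiaminal alkoxide 6 (not isolated)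
Conditions: n-BuLi (1.2 equiv), TMEDA, THF, 0 °C, 1 h; then MeC(O)N(OMe)Me, −78 °C → rt; aq NH4Cl
Reagents that add atoms: N-methoxy-N-methylacetamide CC(=O)N(C)OC
Why: Directed ortho-metalation removes the only ring hydrogen (flanked by two OMe groups), and the Weinreb ketone synthesis stops at the ketone because the chelated tetrahedral adduct survives until work-up.

Step 5
Reactants: 7 1-[2,3,5,6-tetramethoxy-4-(methoxymethoxy)phenyl]ethan-1-one
Product: 9 1-(2,4-dihydroxy-3,5,6-trimethoxyphenyl)ethan-1-one, via bis(dichloroboryl) ether 8 (not isolated)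
Conditions: BCl3 (2.5 equiv), CH2Cl2, −78 → 0 °C; then H2O
Reagents that add atoms: none
Why: Chelation-controlled Lewis-acid demethylation cleaves one OMe ortho to the ketone (the resulting boron chelate deactivates the second) and the MOM acetal falls off in the same operation.

Step 6
Reactants: 9 1-(2,4-dihydroxy-3,5,6-trimethoxyphenyl)ethan-1-one
Product: 10 1-[4-(benzyloxy)-2-hydroxy-3,5,6-trimethoxyphenyl]ethan-1-one
Conditions: BnBr (1.05 equiv), K2CO3 (1.2 equiv), acetone, reflux
Reagents that add atoms: benzyl bromide BrCc1ccccc1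
Why: Regioselective Williamson etherification, since the 2-OH is tied up in a hydrogen bond to the ketone while the more acidic para 4-OH is alkylated.

Step 7
Reactants: 10 1-[4-(benzyloxy)-2-hydroxy-3,5,6-trimethoxyphenyl]ethan-1-one; 11 4-(benzyloxy)benzaldehyde
Product: 13 (E)-1-[4-(benzyloxy)-2-hydroxy-3,5,6-trimethoxyphenyl]-3-[4-(benzyloxy)phenyl]prop-2-en-1-one, via aldol adduct 12 (not isolated)
Conditions: KOH (50% aq, excess), EtOH, rt, 24–48 h; then 1 M HCl
Reagents that add atoms: none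
Why: Claisen–Schmidt crossed aldol condensation of the methyl ketone enolate with a non-enolisable aldehyde, followed by E1cB dehydration to the thermodynamically favoured E-enone; this is the key C–C bond formation joining the two fragments.

Step 8
Reactants: 13 (E)-1-[4-(benzyloxy)-2-hydroxy-3,5,6-trimethoxyphenyl]-3-[4-(benzyloxy)phenyl]prop-2-en-1-one
Product: 15 7-(benzyloxy)-2-[4-(benzyloxy)phenyl]-5,6,8-trimethoxy-4H-chromen-4-one, via flavanone 14 (not isolated)
Conditions: I2 (10 mol %), DMSO, 120 °C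
Reagents that add atoms: none
Why: Intramolecular oxa-Michael addition gives the flavanone, which is dehydrogenated by α-iodination/HI elimination with DMSO as terminal oxidant (I2/DMSO oxidative cyclisation); this is reliable for 6'-methoxychalcones, where Algar–Flynn–Oyamada conditions tend to give aurones.

Step 9
Reactants: 15 7-(benzyloxy)-2-[4-(benzyloxy)phenyl]-5,6,8-trimethoxy-4H-chromen-4-one
Product: 17 7-(benzyloxy)-2-[4-(benzyloxy)phenyl]-3-hydroxy-5,6,8-trimethoxy-4H-chromen-4-one, via flavone oxide 16 (not isolated)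
Conditions: DMDO (3 equiv, acetone solution), CH2Cl2, 0 °C → rt; then p-TsOH (cat.), rt
Reagents that add atoms: dimethyldioxirane CC1(C)OO1
Why: DMDO epoxidation of the C2=C3 enol-ether bond followed by acid-catalysed epoxide opening and loss of H-3 gives the 3-hydroxyflavone, with the aryl benzyl ethers reacting much more slowly.

Step 10
Reactants: 17 7-(benzyloxy)-2-[4-(benzyloxy)phenyl]-3-hydroxy-5,6,8-trimethoxy-4H-chromen-4-one
Product: 18 7-(benzyloxy)-2-[4-(benzyloxy)phenyl]-3,5,6,8-tetramethoxy-4H-chromen-4-one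
Conditions: MeI (3 equiv), K2CO3, DMF, rt
Reagents that add atoms: iodomethane CI
Why: Williamson O-methylation of the only free hydroxyl (the acidic 3-OH enol).

Step 11
Reactants: 18 7-(benzyloxy)-2-[4-(benzyloxy)phenyl]-3,5,6,8-tetramethoxy-4H-chromen-4-one
Product: 19 7-hydroxy-2-(4-hydroxyphenyl)-3,5,6,8-tetramethoxy-4H-chromen-4-one
Conditions: H2 (1 atm), 10% Pd/C, EtOAc/MeOH, rt
Reagents that add atoms: none
Why: Catalytic hydrogenolysis cleaves both benzyl ethers, while the methyl ethers and the tetrasubstituted, vinylogous-ester C2=C3 bond are inert under these conditions.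

**Compound list**
1 | 2,6-dimethoxyphenol | COc1cccc(OC)c1O | starting material
2 | 1,3-dimethoxy-2-(methoxymethoxy)benzene | COCOc1c(OC)cccc1OC | intermediate
3 | 1,5-dibromo-2,4-dimethoxy-3-(methoxymethoxy)benzene | COCOc1c(OC)c(Br)cc(Br)c1OC | intermediate
4 | 1,2,4,5-tetramethoxy-3-(methoxymethoxy)benzene | COCOc1c(OC)c(OC)cc(OC)c1OC | intermediate
5 | [2,3,5,6-tetramethoxy-4-(methoxymethoxy)phenyl]lithium | [Li]c1c(OC)c(OC)c(OCOC)c(OC)c1OC | intermediate
6 | lithium 1-[methoxy(methyl)amino]-1-[2,3,5,6-tetramethoxy-4-(methoxymethoxy)phenyl]ethan-1-olate | CC(O[Li])(N(C)OC)c1c(OC)c(OC)c(OCOC)c(OC)c1OC | intermediate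
7 | 1-[2,3,5,6-tetramethoxy-4-(methoxymethoxy)phenyl]ethan-1-one | CC(=O)c1c(OC)c(OC)c(OCOC)c(OC)c1OC | intermediate
8 | 1-[2,4-bis(dichloroboryloxy)-3,5,6-trimethoxyphenyl]ethan-1-one | CC(=O)c1c(OB(Cl)Cl)c(OC)c(OB(Cl)Cl)c(OC)c1OC | intermediate
9 | 1-(2,4-dihydroxy-3,5,6-trimethoxyphenyl)ethan-1-one | CC(=O)c1c(O)c(OC)c(O)c(OC)c1OC | intermediate
10 | 1-[4-(benzyloxy)-2-hydroxy-3,5,6-trimethoxyphenyl]ethan-1-one | CC(=O)c1c(O)c(OC)c(OCc2ccccc2)c(OC)c1OC | intermediate
11 | 4-(benzyloxy)benzaldehyde | O=Cc1ccc(OCc2ccccc2)cc1 | starting material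
12 | 1-[4-(benzyloxy)-2-hydroxy-3,5,6-trimethoxyphenyl]-3-[4-(benzyloxy)phenyl]-3-hydroxypropan-1-one (racemic) | O=C(CC(O)c1ccc(OCc2ccccc2)cc1)c1c(O)c(OC)c(OCc2ccccc2)c(OC)c1OC | intermediate
13 | (E)-1-[4-(benzyloxy)-2-hydroxy-3,5,6-trimethoxyphenyl]-3-[4-(benzyloxy)phenyl]prop-2-en-1-one | O=C(/C=C/c1ccc(OCc2ccccc2)cc1)c1c(O)c(OC)c(OCc2ccccc2)c(OC)c1OC | intermediate
14 | 7-(benzyloxy)-2-[4-(benzyloxy)phenyl]-5,6,8-trimethoxychroman-4-one (racemic) | O=C1CC(c2ccc(OCc3ccccc3)cc2)Oc2c(OC)c(OCc3ccccc3)c(OC)c(OC)c21 | intermediate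
15 | 7-(benzyloxy)-2-[4-(benzyloxy)phenyl]-5,6,8-trimethoxy-4H-chromen-4-one | O=c1cc(-c2ccc(OCc3ccccc3)cc2)oc2c(OC)c(OCc3ccccc3)c(OC)c(OC)c12 | intermediate
16 | 7-(benzyloxy)-2-[4-(benzyloxy)phenyl]-5,6,8-trimethoxy-2,3-epoxychroman-4-one (racemic) | O=C1C2OC2(c2ccc(OCc3ccccc3)cc2)Oc2c(OC)c(OCc3ccccc3)c(OC)c(OC)c21 | intermediate
17 | 7-(benzyloxy)-2-[4-(benzyloxy)phenyl]-3-hydroxy-5,6,8-trimethoxy-4H-chromen-4-one | O=c1c(O)c(-c2ccc(OCc3ccccc3)cc2)oc2c(OC)c(OCc3ccccc3)c(OC)c(OC)c12 | intermediate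
18 | 7-(benzyloxy)-2-[4-(benzyloxy)phenyl]-3,5,6,8-tetramethoxy-4H-chromen-4-one | COc1c(-c2ccc(OCc3ccccc3)cc2)oc2c(OC)c(OCc3ccccc3)c(OC)c(OC)c2c1=O | intermediate
19 | 7-hydroxy-2-(4-hydroxyphenyl)-3,5,6,8-tetramethoxy-4H-chromen-4-one | COc1c(O)c(OC)c2oc(-c3ccc(O)cc3)c(OC)c(=O)c2c1OC | target

**Totals**
Total step count: 11. Longest linear sequence: 11 steps (1 → 19); aldehyde 11 is bought.

**Three steps most likely to fail, with fallbacks**

Step 3 (double Cu-catalysed methoxylation; risk of incomplete exchange or hydrodebromination). The fallback sets out from 3 and comes back at 4. Palladium-catalysed hydroxylation of both C–Br bonds (Pd2(dba)3, tBuXPhos, KOH, dioxane/H2O, 100 °C) gives 4,6-dimethoxy-5-(methoxymethoxy)benzene-1,3-diol F1. This air-sensitive diol is methylated directly (MeI, K2CO3, DMF, rt) to give 4, so the C–O bonds are made by Pd coupling to the phenol and the methyl groups are added afterwards.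

Step 5 (BCl3; risk of over-demethylation at the second ortho-OMe or at the OMe groups next to the freed 4-OH). The fallback sets out from 7 and comes back at 10, bypassing 9. It separates the two deprotections and replaces the strong Lewis acid with a chelation-only reagent that tolerates a remote benzyl ether. Mild methanolysis of the MOM acetal (cat. HCl, MeOH, rt) gives 1-(4-hydroxy-2,3,5,6-tetramethoxyphenyl)ethan-1-one F2. Benzylation (BnBr, K2CO3, DMF) gives 1-[4-(benzyloxy)-2,3,5,6-tetramethoxyphenyl]ethan-1-one F3. Regioselective mono-demethylation ortho to the ketone with MgI2·OEt2 (toluene/Et2O, 60 °C; iodide attack on the magnesium chelate) then gives 10.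

Step 9 (DMDO epoxidation; risk of sluggish reaction of the electron-poor chromone double bond and competing benzylic oxidation of the benzyl ethers). The fallback sets out from 15 and comes back at 17, replacing electrophilic oxidation with C–H deprotonation. LDA (THF, −78 °C) gives the 3-lithioflavone {7-(benzyloxy)-2-[4-(benzyloxy)phenyl]-5,6,8-trimethoxy-4-oxo-4H-chromen-3-yl}lithium F4. Trapping with B(OMe)3 gives dimethyl {7-(benzyloxy)-2-[4-(benzyloxy)phenyl]-5,6,8-trimethoxy-4-oxo-4H-chromen-3-yl}boronate F5. Oxidation of the C–B bond (H2O2, AcOH, 0 °C → rt) gives 17.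

**Further compounds**
F1 | step 3 | 4,6-dimethoxy-5-(methoxymethoxy)benzene-1,3-diol | COCOc1c(OC)c(O)cc(O)c1OC
F2 | step 5 | 1-(4-hydroxy-2,3,5,6-tetramethoxyphenyl)ethan-1-one | CC(=O)c1c(OC)c(OC)c(O)c(OC)c1OC
F3 | step 5 | 1-[4-(benzyloxy)-2,3,5,6-tetramethoxyphenyl]ethan-1-one | CC(=O)c1c(OC)c(OC)c(OCc2ccccc2)c(OC)c1OC
F4 | step 9 | {7-(benzyloxy)-2-[4-(benzyloxy)phenyl]-5,6,8-trimethoxy-4-oxo-4H-chromen-3-yl}lithium | [Li]c1c(-c2ccc(OCc3ccccc3)cc2)oc2c(OC)c(OCc3ccccc3)c(OC)c(OC)c2c1=O
F5 | step 9 | dimethyl {7-(benzyloxy)-2-[4-(benzyloxy)phenyl]-5,6,8-trimethoxy-4-oxo-4H-chromen-3-yl}boronate | COB(OC)c1c(-c2ccc(OCc3ccccc3)cc2)oc2c(OC)c(OCc3ccccc3)c(OC)c(OC)c2c1=O
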